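The earlier runs and the new flask are calculated from invented constants; scatter was added.

**My call.** I commit to ochre as the longer; you asked for a quick number, and here is why.

| setting | epsilon | eta | violet | ochre |
|---|---|---|---|---|
| free monomer | 0.020 M | 0.010 M | 0.020 M | 0.020 M |
| transfer agent | 1.3 mM | 2 mM | 2.00 mM | 2.00 mM |
| protic impurity | 0.40 mM | 0.40 mM | 0.400 mM | 0.400 mM |
| pre-initiator | 40 µM | 40 µM | 40 µM | 20 µM |
| remark | run made earlier | run made earlier |  |  |
| time |  |  | 25 min | 25 min |

- epsilon (time / min: monomer in chains / %, free monomer / %): 0.417: 0, 100; 1.00: 3, 99; 2.00: 13, 84; 5.00: 65, 35
- eta (time / min: monomer in chains / %, free monomer / %): 0.667: 2, 95; 2.00: 5, 88; 3.00: 17, 80; 5.00: 45, 53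

(each reading ± 1.5 percentage points)

- the average divides the monomer in chains by the number of chains begun, living and dead together
- the earlier runs do not show the number of chains; that part of a forecast is a guess
- no earlier run changes the charge of pre-initiator; that part of a forecast is a guess

- which of the two ends with the longer chains by the average number of monomer units in a chain (chains begun, living or dead) ("neither" if they lie within 10%) (violet / ochre / neither)
- average number of monomer units in a chain (chains begun, living or dead) at the end, violet
- average number of monomer units in a chain (chains begun, living or dead) at the end, ochre

**Fraction left.** I work with what is left of the monomer. In eta, free monomer and monomer in chains leave a mean gap of 3.75%, as a reading. The [protic impurity] charge is 4.00% of the [free monomer] charge there. So I read the impurity as consuming monomer one for one, outside the chains.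

**Transfer agent.** The late slope of ln(fraction left), a pseudo-first-order constant, reads 0.292 /min in epsilon. It reads 0.206 /min in eta, which is lower with more agent. Eta also has half the monomer, so this proves nothing. My guess is that the agent ends chains and does not restart them.

**Charge floor.** For violet I reckon 490 units. This is the charge floor: monomer not quenched, divided by pre-initiator charged, on my assumption of at most one chain per pre-initiator. Fewer chains lift the length above it. Monomer left free lowers it, so it is an estimate and not a strict bound. Ochre's floor is 980, twice violet's.

**Your forecast.** It says neither, with 9 for violet and 8.5 for ochre: “Pre-initiator adds few chains”. My floors stand far above those lengths. I count chains from the pre-initiator; your forecast expects transfer agent and impurity to set their number.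

**The flask.** The longer chains are in ochre: 1770 against 1350 for violet. Both exceed their floors, but the ratio is 1.31, not the floors' 2.00.

    free monomer + initiator → living end + monomer in chains (k = 0.420 /M/s)
    free monomer + living end → monomer in chains + living end, rate k2*[living end]*[free monomer] (k = 2000 /M/s)
    living end + transfer agent → dead chain (kL = 3.60 /M/s)
    protic impurity + free monomer → quenched substrate (k = 13.0 /M/s)
    pre-initiator → initiator (k = 0.00110 /s)

**Neighbour flask.** This is ochre with 8.0 × 10⁻⁴ M of transfer agent. The floor has no agent in it, so it stays 980. The neighbour flask reaches 2770 units, 2.83 times that floor, with 96.9% of the monomer in chains. That makes 6.98 µM of chains begun from 20 µM of pre-initiator charged.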